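**Retrosynthetic overview**

1. The target is 7-O-methylagathisflavone, two apigenin units joined from C6 of the 7-O-methylated unit (unit 1) to C8 of the other (unit 2). The plan rests on ring A of unit 1, a phloroglucinol ring with three different oxygens. The axis carbon C6 sits between the free 5-OH and the 7-OMe, and the oxygen on C8a (the later O1) lies para to it.
2. Late disconnections are the five O-benzyl groups and then ring C of unit 1 at O1–C2 (6-endo closure of an o-hydroxyaryl ynone). Its three carbons are attached to C4a by ortho-formylation, acetylide addition and oxidation.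
3. In the key disconnection, ring A of unit 1 is cut into a four-carbon piece (C5, C4a, C8a, C8, from 3-(4-methoxybenzyloxy)cyclobutenone) and a two-carbon piece (C6, C7, from an 8-(methoxyethynyl)flavone). A benzannulation cascade makes C5–C6 and C7–C8 and recloses C4a–C5, so no aryl–aryl coupling is needed and the axis starts as the sp–sp2 bond of an alkynylation.
4. Unit 2 comes from phloroacetophenone by the chalcone route, iodination at C8, and Negishi alkynylation with a zinc acetylide made from trichloroethylene and methanol.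
5. Ring order: ring C of unit 2 (its rings A and B are bought), then ring A of unit 1, then ring C of unit 1 (its ring B is bought).

Key step: step 8

Assumption: the SMILES fixes no sense for the C6–C8'' axis, so the biaryl is carried and delivered as the racemate. 3-Ethoxycyclobut-2-en-1-one and 1-(benzyloxy)-4-ethynylbenzene are taken as catalogue compounds.

**Step 1**
Reactants: 1 2',4',6'-trihydroxyacetophenone
Product: 2 2'-hydroxy-4',6'-bis(benzyloxy)acetophenone
Conditions: BnBr (2.1 equiv), K2CO3 (2.2 equiv), acetone, reflux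
Reagents that add atoms: benzyl bromide, BrCc1ccccc1
Why: In this Williamson etherification the para OH and one ortho OH are alkylated, and the last OH, hydrogen-bonded to the acetyl carbonyl, is too poor a nucleophile to react when the halide is limited.

**Step 2**
Reactants: 2 2'-hydroxy-4',6'-bis(benzyloxy)acetophenone, 3 4-(benzyloxy)benzaldehyde
Product: 4 (E)-2'-hydroxy-4,4',6'-tris(benzyloxy)chalcone
Conditions: KOH (aq 50%), EtOH–THF, rt; then dil. HCl
Reagents that add atoms: none
Why: Claisen–Schmidt condensation of the methyl ketone enolate with a non-enolisable aldehyde, followed by E1cB dehydration, should give the conjugated (E)-enone.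

**Step 3**
Reactants: 4 (E)-2'-hydroxy-4,4',6'-tris(benzyloxy)chalcone
Product: 5 5,7,4'-tribenzyloxyflavone (tri-O-benzylapigenin)
Conditions: I2 (10 mol %), DMSO, 130 °C
Reagents that add atoms: none
Why: Iodine-catalysed oxidative cyclisation of a 2'-hydroxychalcone closes ring C of unit 2 in the 6-endo oxa-Michael sense and dehydrogenates it, with DMSO as the terminal oxidant.

**Step 4**
Reactants: 5 5,7,4'-tribenzyloxyflavone
Product: 6 8-iodo-5,7,4'-tribenzyloxyflavone
Conditions: NIS (1.05 equiv), TFA (10 mol %), MeCN–CH2Cl2, 0 °C → rt, dark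
Reagents that add atoms: N-iodosuccinimide, O=C1CCC(=O)N1I
Why: In this electrophilic aromatic iodination, 5,7-dialkoxyflavones with the 5-oxygen alkylated react at C8, which lies between O1 and one benzyloxy group, rather than at C6, which is wedged between two benzyloxy groups.

**Step 5**
Reactants: 7 trichloroethylene, 8 methanol
Product: 11 (E)-1,2-dichloro-1-methoxyethene, via potassium methoxide 9 (not isolated), via dichloroacetylene 10 (not isolated)
Conditions: 8 (1.1 equiv), KH (1.0 equiv), THF, 0 °C; then 7 (1.0 equiv), −50 °C → rt, under Ar; distillation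
Reagents that add atoms: none
Why: Base-induced dehydrochlorination followed by anti addition of methanol to the transient chloroalkyne is the standard route from trichloroethylene to (E)-1,2-dichlorovinyl ethers.

**Step 6**
Reactants: 11 (E)-1,2-dichloro-1-methoxyethene, 6 8-iodo-5,7,4'-tribenzyloxyflavone
Product: 15 8-(methoxyethynyl)-5,7,4'-tribenzyloxyflavone, via chloro(methoxy)ethyne 12 (not isolated), via lithium methoxyacetylide 13 (not isolated), via methoxyethynylzinc chloride 14 (not isolated)
Conditions: 11 (2.5 equiv), n-BuLi (5.0 equiv), THF, −78 → −40 °C; ZnCl2 (2.6 equiv), −78 → 0 °C; then 6 (1 equiv), Pd(PPh3)4 (5 mol %), THF, rt → 45 °C; filtration through basic alumina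
Reagents that add atoms: none
Why: Elimination and chlorine–lithium exchange convert the dichlorovinyl ether into the lithium alkoxyacetylide, and after transmetalation to zinc a Negishi alkynylation of the aryl iodide, a known entry to 1-alkoxy-2-arylacetylenes, forms the unhindered sp–sp2 bond that later becomes the biaryl axis.

**Step 7**
Reactants: 16 3-ethoxycyclobut-2-en-1-one, 17 4-methoxybenzyl alcohol
Product: 18 3-(4-methoxybenzyloxy)cyclobut-2-en-1-one
Conditions: 17 (1.2 equiv), PPTS (5 mol %), toluene, 40 °C, reduced pressure (EtOH removed)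
Reagents that add atoms: none
Why: Acid-catalysed vinylogous transesterification (addition–elimination at C3) is driven by removal of ethanol, and the same carbon is known to exchange its ethoxy group for OH in cold dilute acid.

**Step 8**
Reactants: 15 8-(methoxyethynyl)-5,7,4'-tribenzyloxyflavone, 18 3-(4-methoxybenzyloxy)cyclobut-2-en-1-one
Product: 23 8-[2-hydroxy-6-methoxy-4-(4-methoxybenzyloxy)phenyl]-5,7,4'-tribenzyloxyflavone, via vinylketene 19 (not isolated), via vinylcyclobutenone adduct 20 (not isolated), via dienylketene 21 (not isolated), via cyclohexadienone tautomer 22 (not isolated)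
Conditions: 15 (1 equiv, 0.5 M), 18 (3 equiv, in three portions), toluene, sealed vessel, 120 → 150 °C; then K2CO3, MeOH–THF, rt
Reagents that add atoms: none
Why: Heat opens 18 in a conrotatory four-electron electrocyclic reaction to the vinylketene 19, whose ketene C=C bond adds to the triple bond of 15 in a [2+2] cycloaddition to give 20. A second four-electron opening turns 20 into the dienylketene 21, which closes carbocyclic ring A of unit 1 by a six-electron electrocyclisation (C4a–C5 bond) to 22, and enolisation of 22 gives the phenol 23. The closest known reaction type is the Danheiser benzannulation of cyclobutenones with 1-alkoxyalkynes itself, in which the second ring opening always involves a 3-alkoxycyclobutenone, so 18 should open as well, if at a higher temperature than a 3-alkyl analogue. The selectivity needed is the orientation of the [2+2] step: the methoxy group makes the aryl-bearing alkyne carbon the nucleophilic end, which bonds to the electrophilic ketene carbonyl carbon (C5–C6), while the methoxy-bearing carbon bonds to the ketene alpha carbon (C7–C8), and this places the flavonyl group between the new 5-OH and the 7-OMe and leaves the PMB-oxy group para to it. No stereocentre remains, since C4 of 20 becomes trigonal again on ring opening, and the C6–C8'' axis forms as a racemate. A methyl ynol ether has no beta hydrogen for retro-ene loss of an alkene, the linear alkyne keeps the two ortho oxygens of unit 2 away from the reacting carbon, portionwise surplus 18 offsets ketene dimerisation, and the closing methanolysis returns any 23 that surplus 19 has acylated.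

**Step 9**
Reactants: 23 8-[2-hydroxy-6-methoxy-4-(4-methoxybenzyloxy)phenyl]-5,7,4'-tribenzyloxyflavone
Product: 24 8-[3-formyl-2-hydroxy-6-methoxy-4-(4-methoxybenzyloxy)phenyl]-5,7,4'-tribenzyloxyflavone
Conditions: MgCl2 (anhydrous, 4 equiv), Et3N (6 equiv), (CH2O)n (10 equiv), MeCN–THF, reflux; then 1 M HCl
Reagents that add atoms: paraformaldehyde (formaldehyde unit), C=O
Why: In the magnesium-mediated ortho-formylation of phenols (Casnati–Skattebøl) the metal bound to the phenolate delivers formaldehyde to an ortho carbon, C6 is blocked so only C4a can react, and a second formaldehyde accepts the hydride.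

**Step 10**
Reactants: 24 8-[3-formyl-2-hydroxy-6-methoxy-4-(4-methoxybenzyloxy)phenyl]-5,7,4'-tribenzyloxyflavone
Product: 25 8-[2-(benzyloxy)-3-formyl-6-methoxy-4-(4-methoxybenzyloxy)phenyl]-5,7,4'-tribenzyloxyflavone
Conditions: BnBr (1.5 equiv), K2CO3, DMF, 50 °C
Reagents that add atoms: benzyl bromide, BrCc1ccccc1
Why: Williamson etherification caps the 5-OH of unit 1, so that later only the oxygen on C8a can close the pyranone and the 6,8''-linkage cannot drift to an 8,8''-linkage.

**Step 11**
Reactants: 25 8-[2-(benzyloxy)-3-formyl-6-methoxy-4-(4-methoxybenzyloxy)phenyl]-5,7,4'-tribenzyloxyflavone, 26 1-(benzyloxy)-4-ethynylbenzene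
Product: 28 propargylic alcohol of 25 [CH(OH)–C≡C–C6H4-4-OBn on C4a of unit 1], via lithium 4-(benzyloxy)phenylacetylide 27 (not isolated)
Conditions: 26 (1.3 equiv), n-BuLi (1.2 equiv), THF, −78 °C; then 25, −78 °C; then H2O
Reagents that add atoms: none
Why: A lithium acetylide adds 1,2 to the aldehyde, which at −78 °C is far more electrophilic than the vinylogous-ester carbonyl of the flavone, and the carbinol centre forms without control and is erased in the next step.

**Step 12**
Reactants: 28 propargylic alcohol
Product: 29 ynone [C(=O)–C≡C–C6H4-4-OBn on C4a of unit 1]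
Conditions: Dess–Martin periodinane (1.3 equiv), CH2Cl2, 0 °C → rt
Reagents that add atoms: none
Why: Dess–Martin oxidation of a benzylic propargylic alcohol is mild and neutral enough to leave the PMB ether, the benzyl ethers and the flavone untouched.

**Step 13**
Reactants: 29 ynone
Product: 31 5,4',5'',7'',4'''-penta-O-benzyl-7-O-methylagathisflavone, via o-hydroxyaryl ynone 30 (not isolated)
Conditions: DDQ (1.5 equiv), CH2Cl2–H2O (18:1), 0 °C → rt; aq NaHCO3 wash; then DMAP (20 mol %), DMF, 40 °C
Reagents that add atoms: none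
Why: DDQ cleaves only the PMB ether (hydride abstraction assisted by the p-methoxy group, plain benzyl ethers stay) and so frees only the C8a oxygen, and DMAP-catalysed conjugate addition–elimination on the ynone enforces the 6-endo-dig O1–C2 closure to the flavone instead of the 5-exo closure to an aurone.

**Step 14**
Reactants: 31 5,4',5'',7'',4'''-penta-O-benzyl-7-O-methylagathisflavone
Product: 32 7-O-methylagathisflavone (CNP0246647.0)
Conditions: H2 (1 atm), 10% Pd/C, THF–MeOH, rt
Reagents that add atoms: none
Why: Catalytic hydrogenolysis removes the five aryl benzyl ethers, while the methyl ether and the pyranone double bonds are inert at atmospheric pressure and room temperature.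

**Compound list**

1 | 2',4',6'-trihydroxyacetophenone | CC(=O)c1c(O)cc(O)cc1O | starting material
2 | 2'-hydroxy-4',6'-bis(benzyloxy)acetophenone | CC(=O)c1c(O)cc(OCc2ccccc2)cc1OCc1ccccc1 | intermediate
3 | 4-(benzyloxy)benzaldehyde | O=Cc1ccc(OCc2ccccc2)cc1 | starting material
4 | (E)-2'-hydroxy-4,4',6'-tris(benzyloxy)chalcone | O=C(/C=C/c1ccc(OCc2ccccc2)cc1)c1c(O)cc(OCc2ccccc2)cc1OCc1ccccc1 | intermediate
5 | 5,7,4'-tribenzyloxyflavone | O=c1cc(-c2ccc(OCc3ccccc3)cc2)oc2cc(OCc3ccccc3)cc(OCc3ccccc3)c12 | intermediate
6 | 8-iodo-5,7,4'-tribenzyloxyflavone | O=c1cc(-c2ccc(OCc3ccccc3)cc2)oc2c(I)c(OCc3ccccc3)cc(OCc3ccccc3)c12 | intermediate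
7 | trichloroethylene | ClC=C(Cl)Cl | starting material
8 | methanol | CO | starting material
9 | potassium methoxide | C[O-].[K+] | intermediate
10 | dichloroacetylene | ClC#CCl | intermediate
11 | (E)-1,2-dichloro-1-methoxyethene | CO/C(Cl)=C\Cl | intermediate
12 | chloro(methoxy)ethyne | COC#CCl | intermediate
13 | lithium methoxyacetylide | COC#C[Li] | intermediate
14 | methoxyethynylzinc chloride | COC#C[Zn]Cl | intermediate
15 | 8-(methoxyethynyl)-5,7,4'-tribenzyloxyflavone | COC#Cc1c(OCc2ccccc2)cc(OCc2ccccc2)c2c(=O)cc(-c3ccc(OCc4ccccc4)cc3)oc12 | intermediate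
16 | 3-ethoxycyclobut-2-en-1-one | CCOC1=CC(=O)C1 | starting material
17 | 4-methoxybenzyl alcohol | COc1ccc(CO)cc1 | starting material
18 | 3-(4-methoxybenzyloxy)cyclobut-2-en-1-one | COc1ccc(COC2=CC(=O)C2)cc1 | intermediate
19 | 3-(4-methoxybenzyloxy)buta-1,3-dien-1-one (vinylketene) | C=C(OCc1ccc(OC)cc1)C=C=O | intermediate
20 | 2-(5,7,4'-tribenzyloxyflavon-8-yl)-3-methoxy-4-[1-(4-methoxybenzyloxy)vinyl]cyclobut-2-en-1-one, racemic at C4 | COC1=C(c2c(OCc3ccccc3)cc(OCc3ccccc3)c3c(=O)cc(-c4ccc(OCc5ccccc5)cc4)oc23)C(=O)C1C(=C)OCc1ccc(OC)cc1 | intermediate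
21 | 2-(5,7,4'-tribenzyloxyflavon-8-yl)-3-methoxy-5-(4-methoxybenzyloxy)hexa-1,3,5-trien-1-one, chain ends cis about C3=C4 | O=C=C(c1c(OCc2ccccc2)cc(OCc2ccccc2)c2c(=O)cc(-c3ccc(OCc4ccccc4)cc3)oc12)/C(OC)=C\C(=C)OCc1ccc(OC)cc1 | intermediate
22 | 2-(5,7,4'-tribenzyloxyflavon-8-yl)-3-methoxy-5-(4-methoxybenzyloxy)cyclohexa-2,4-dien-1-one | COC1=C(c2c(OCc3ccccc3)cc(OCc3ccccc3)c3c(=O)cc(-c4ccc(OCc5ccccc5)cc4)oc23)C(=O)CC(OCc2ccc(OC)cc2)=C1 | intermediate
23 | 8-[2-hydroxy-6-methoxy-4-(4-methoxybenzyloxy)phenyl]-5,7,4'-tribenzyloxyflavone, racemic axis | COc1cc(OCc2ccc(OC)cc2)cc(O)c1-c1c(OCc2ccccc2)cc(OCc2ccccc2)c2c(=O)cc(-c3ccc(OCc4ccccc4)cc3)oc12 | intermediate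
24 | 8-[3-formyl-2-hydroxy-6-methoxy-4-(4-methoxybenzyloxy)phenyl]-5,7,4'-tribenzyloxyflavone, racemic axis | COc1cc(OCc2ccc(OC)cc2)c(C=O)c(O)c1-c1c(OCc2ccccc2)cc(OCc2ccccc2)c2c(=O)cc(-c3ccc(OCc4ccccc4)cc3)oc12 | intermediate
25 | 8-[2-(benzyloxy)-3-formyl-6-methoxy-4-(4-methoxybenzyloxy)phenyl]-5,7,4'-tribenzyloxyflavone, racemic axis | COc1cc(OCc2ccc(OC)cc2)c(C=O)c(OCc2ccccc2)c1-c1c(OCc2ccccc2)cc(OCc2ccccc2)c2c(=O)cc(-c3ccc(OCc4ccccc4)cc3)oc12 | intermediate
26 | 1-(benzyloxy)-4-ethynylbenzene | C#Cc1ccc(OCc2ccccc2)cc1 | starting material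
27 | lithium 4-(benzyloxy)phenylacetylide | [Li]C#Cc1ccc(OCc2ccccc2)cc1 | intermediate
28 | 8-{2-(benzyloxy)-3-[3-(4-benzyloxyphenyl)-1-hydroxyprop-2-yn-1-yl]-6-methoxy-4-(4-methoxybenzyloxy)phenyl}-5,7,4'-tribenzyloxyflavone, carbinol centre uncontrolled, racemic axis | COc1cc(OCc2ccc(OC)cc2)c(C(O)C#Cc2ccc(OCc3ccccc3)cc2)c(OCc2ccccc2)c1-c1c(OCc2ccccc2)cc(OCc2ccccc2)c2c(=O)cc(-c3ccc(OCc4ccccc4)cc3)oc12 | intermediate
29 | 8-{2-(benzyloxy)-3-[3-(4-benzyloxyphenyl)prop-2-ynoyl]-6-methoxy-4-(4-methoxybenzyloxy)phenyl}-5,7,4'-tribenzyloxyflavone | COc1cc(OCc2ccc(OC)cc2)c(C(=O)C#Cc2ccc(OCc3ccccc3)cc2)c(OCc2ccccc2)c1-c1c(OCc2ccccc2)cc(OCc2ccccc2)c2c(=O)cc(-c3ccc(OCc4ccccc4)cc3)oc12 | intermediate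
30 | 8-{2-(benzyloxy)-3-[3-(4-benzyloxyphenyl)prop-2-ynoyl]-4-hydroxy-6-methoxyphenyl}-5,7,4'-tribenzyloxyflavone | COc1cc(O)c(C(=O)C#Cc2ccc(OCc3ccccc3)cc2)c(OCc2ccccc2)c1-c1c(OCc2ccccc2)cc(OCc2ccccc2)c2c(=O)cc(-c3ccc(OCc4ccccc4)cc3)oc12 | intermediate
31 | 5,4',5'',7'',4'''-penta-O-benzyl-7-O-methylagathisflavone, racemic axis | COc1cc2oc(-c3ccc(OCc4ccccc4)cc3)cc(=O)c2c(OCc2ccccc2)c1-c1c(OCc2ccccc2)cc(OCc2ccccc2)c2c(=O)cc(-c3ccc(OCc4ccccc4)cc3)oc12 | intermediate
32 | 7-O-methylagathisflavone (CNP0246647.0), racemic axis | COc1cc2oc(-c3ccc(O)cc3)cc(=O)c2c(O)c1-c1c(O)cc(O)c2c(=O)cc(-c3ccc(O)cc3)oc12 | target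

**Step count**

Total step count: 14. Longest linear sequence: 12 steps (steps 1, 2, 3, 4, 6, 8, 9, 10, 11, 12, 13, 14).

**Steps most likely to fail**

1. **Step 8.**
   - Risk: the vinylogous-ester cyclobutenone may open only reluctantly. At the temperature then required, ketene dimerisation and slow decay of the ynol ether could outrun the [2+2] addition at the flanked alkyne carbon.
   - Fallback: the axis is made by a Suzuki–Miyaura coupling of two finished flavones. The fallback sets out from 6, which is borylated (B2pin2, PdCl2(dppf), KOAc, dioxane, 90 °C) to 5,7,4'-tribenzyloxyflavone-8-boronic acid pinacol ester F1.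
   - Commercial genkwanin (5,4'-dihydroxy-7-methoxyflavone) is benzylated at its non-chelated 4'-OH (BnBr, 1 equiv, K2CO3, acetone) to 4'-O-benzylgenkwanin F2.
   - F2 is iodinated at C6 under the direction of the free 5-OH (benzyltrimethylammonium dichloroiodate, CaCO3, CH2Cl2–MeOH) to 4'-O-benzyl-6-iodogenkwanin F3, and this is benzylated (BnBr, K2CO3, DMF) to 5,4'-di-O-benzyl-6-iodogenkwanin F4.
   - Coupling of F1 with F4 (Pd2(dba)3, SPhos, K3PO4, toluene–H2O, 100 °C) comes back to the route at 31.

2. **Step 6.**
   - Risk: coupling at the doubly ortho-substituted iodide may be slow, which would allow reduction of the C–I bond and attack of basic organometallic residues on the pyranone. The triple bond may also hydrate during isolation.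
   - Fallback: the in-situ zinc reagent is replaced by an isolable, base-free tin acetylide. Setting out from 11, lithium methoxyacetylide 13 is generated as in step 6 and quenched with Bu3SnCl to give tributyl(methoxyethynyl)stannane F5, which is distilled.
   - A Stille coupling of F5 with 6 (Pd(PPh3)4, CuI, toluene–DMF, 60 °C) comes back to the route at 15.

3. **Step 7.**
   - Risk: the exchange may stay incomplete, the benzylic alcohol may self-condense under acid, or the strained ring may be opened by alcoholysis at the carbonyl group.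
   - Fallback: setting out from 16, cold dilute HCl hydrolyses the enol ether to cyclobutane-1,3-dione F6, a strongly acidic vinylogous acid.
   - F6 is O-alkylated with 17 under neutral Mitsunobu conditions (PPh3, DIAD, THF, 0 °C), which comes back to the route at 18.

**Further compounds**

F1 | step 8 | 5,7,4'-tribenzyloxyflavone-8-boronic acid pinacol ester | CC1(C)OB(OC1(C)C)c1c(OCc2ccccc2)cc(OCc2ccccc2)c2c(=O)cc(-c3ccc(OCc4ccccc4)cc3)oc12
F2 | step 8 | 4'-O-benzylgenkwanin | COc1cc(O)c2c(=O)cc(-c3ccc(OCc4ccccc4)cc3)oc2c1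
F3 | step 8 | 4'-O-benzyl-6-iodogenkwanin | COc1cc2oc(-c3ccc(OCc4ccccc4)cc3)cc(=O)c2c(O)c1I
F4 | step 8 | 5,4'-di-O-benzyl-6-iodogenkwanin | COc1cc2oc(-c3ccc(OCc4ccccc4)cc3)cc(=O)c2c(OCc2ccccc2)c1I
F5 | step 6 | tributyl(methoxyethynyl)stannane | CCCC[Sn](CCCC)(CCCC)C#COC
F6 | step 7 | cyclobutane-1,3-dione | O=C1CC(=O)C1
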